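Take the easy step first and read the opening of the midnight run.

| flask | J | D | remark | time |
|---|---|---|---|---|
| midnight | 10 mM | 6.7 mM | run made earlier |  |
| Thursday's | 10 mM | 10.0 mM |  | 6.0 h |
| Saturday's | 10 mM | 15.0 mM |  | 6.0 h |
| Wednesday's | 10 mM | 20.0 mM |  | 6.0 h |

midnight run (percent of the J charged)

| time / h | Z / % | J / % |
|---|---|---|
| 0.250 | 0 | 89.7 |
| 0.667 | 3.5 | 78.3 |
| 1.33 | 7.1 | 68.2 |
| 2.00 | 8.8 | 62.2 |
| 2.50 | 11.7 | 59.5 |
| 3.00 | 8.9 | 56.3 |
| 4.00 | 6.7 | 54.3 |

(standard deviation of a reading: 1 percentage point)

- the numbers in the tables scatter with a standard deviation of 1 percentage point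
- no earlier run changes the charge of D; that part of a forecast is a guess

- Z at the end, in percent of the J charged, for each flask in turn (Thursday's, Saturday's, Wednesday's)

In that run J reads 89.7% at 0.250 h with [D] = 6.7 mM charged, an apparent first-order loss, read from one point, of 0.435 h⁻¹. Scale it with [D], and my estimate of the half-life of J at the start is 1.07 h in Thursday's flask and 0.534 h in Wednesday's. That is the fast rung.

Climb to the next one. In the midnight run Z reads 11.7% at 2.50 h, above the 8.8% and 8.9% on either side: put the crossing, where the making of Z drops below its loss, somewhere near there, as a reading from scattered points.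

Now take the slow rung. Z sags from 8.9% at 3.00 h to 6.7% at 4.00 h, which gives a sag clock, the half-life of Z on its descent, of 2.44 h. Treat it as rough, since it rests on two readings. The first exchange in Thursday's flask runs faster than the sag, and the asked 6.0 h spans 2.46 sag clocks. So I read the end of the three flasks as a point on a descent, later than the midnight run's crossing.

The forecast says 13%, 23% and 33%, on the ground that “Six hours should nearly reach this”, meaning an equilibrium. There my reading differs.

The flasks give 13.6%, 24.1% and 32.5%, so the forecast stands within its margin.

    J + D → Q + E (k = 1.17 L mol⁻¹ min⁻¹)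
    E + D → Q + Z (k = 1.83 L mol⁻¹ min⁻¹)
    Z ⇌ G (K = 5.00, k = 0.00460 min⁻¹)

In Thursday's flask at 6.00 h, with each step taken net, Z is made at 0.268 of the rate at which it is used up, and the sag clock on its own takes the 18.9% of 3.00 h down to 8.06%, against 13.6% in the flask. In Wednesday's flask the same clock takes 43.4% down to 18.5%, against 32.5%, with D going from 22.8% of its charge at 3.00 h to 12.1% at 6.00 h.

Readings and results stem from a simulated flask with made-up constants; scatter was added.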